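The route disconnects the oxolane at O1–C2 and the linker at C1–C2'. The target's 2,5-trans oxolane (O1, C2–C5), whose C2 carries the exocyclic C1 methylene bound to sp2 carbon C2' of ring C, is what results when a C5 alkoxide and an alkenyl group add across a terminal C1=C2 alkene. A palladium-catalysed carboetherification therefore forms O1–C2 and C1–C2', closes the oxolane and sets C2 in one operation. Its precursors are the open-chain (3S,5R,6E)-dienediol bearing a vinyl group on C3, built from (S)-citramalic acid, and an S-configured 2-bromo-3-methoxy-6-silyloxycyclohexenone standing for ring C.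

Key step: step 12

Locants: oxolane O1, C2 (bearing C1H2), C3 (methyl carbinol), C4, C5 (bearing the dienyl chain C6–C12); ring C is C1'–C6', with C2' bonded to C1 and C4' the secondary carbinol.
Remark: ring C of the target is an enolised 1,3-dione whose two enol forms interconvert, so a vinylogous ester on either carbonyl hydrolyses to the same compound.
Assumption: in the lipase-catalysed acetylation of step 9 the R alcohol is taken to react faster (the usual preference for cyclic α-hydroxy ketones, the carbonyl carbon acting as the large group), so the S alcohol is the one recovered.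

Step 1
Reactants: 1 (S)-citramalic acid
Product: 2 2-[(4S)-2,2,4-trimethyl-5-oxo-1,3-dioxolan-4-yl]acetic acid
Conditions: 2,2-dimethoxypropane (solvent), p-TsOH·H2O (cat.), rt
Reagents that add atoms: 2,2-dimethoxypropane, COC(C)(C)OC
Why: Acid-catalysed acetal exchange (acetonide formation) should close the five-membered dioxolanone across the tertiary hydroxyl and the adjacent carboxyl in preference to the six-membered alternative, as with malic acid, leaving the CH2CO2H arm free and the future C3 stereocentre untouched.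

Step 2
Reactants: 2 2-[(4S)-2,2,4-trimethyl-5-oxo-1,3-dioxolan-4-yl]acetic acid
Product: 3 2-[(4S)-2,2,4-trimethyl-5-oxo-1,3-dioxolan-4-yl]acetyl chloride
Conditions: (COCl)2, DMF (cat.), CH2Cl2, 0 °C to rt; used crude
Reagents that add atoms: oxalyl chloride, O=C(Cl)C(=O)Cl
Why: Vilsmeier-type activation with oxalyl chloride and catalytic DMF (acid chloride formation) is neutral enough for the dioxolanone to survive.

Step 3
Reactants: 4 6-methylhept-5-en-2-one
Product: 6 6-methylhept-5-en-1-yne, via enol phosphate 5 (not isolated)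
Conditions: LiN(iPr)2 (1.05 equiv), THF, −78 °C; ClP(O)(OEt)2, −78 °C to rt; LiN(iPr)2 (2.3 equiv), THF, −78 °C to rt; H2O
Reagents that add atoms: none
Why: Kinetic deprotonation at the methyl group, O-phosphorylation and base-induced elimination of the enol phosphate constitute the Negishi conversion of a methyl ketone into a terminal alkyne, to which the remote trisubstituted alkene is inert.

Step 4
Reactants: 6 6-methylhept-5-en-1-yne; 3 2-[(4S)-2,2,4-trimethyl-5-oxo-1,3-dioxolan-4-yl]acetyl chloride
Product: 9 (5S)-5-[(3E)-4,8-dimethyl-2-oxonona-3,7-dien-1-yl]-2,2,5-trimethyl-1,3-dioxolan-4-one, via alkenyldimethylalane 7 (not isolated), via alkenylzinc chloride 8 (not isolated)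
Conditions: AlMe3 (2 equiv), Cp2ZrCl2 (0.25 equiv), CH2Cl2, 0 °C to rt; volatiles removed in vacuo; ZnCl2 (1 equiv), THF, 0 °C; then 3, Pd(PPh3)4 (5 mol %), THF, 0 °C to rt
Reagents that add atoms: trimethylaluminium, C[Al](C)C
Why: Zirconium-catalysed syn-carboalumination (Negishi) places methyl on the internal and aluminium on the terminal alkyne carbon, which fixes the 6E geometry, and the derived alkenylzinc is acylated by the acid chloride under Pd(PPh3)4 catalysis (Negishi acylation), a coupling that leaves ester-type carbonyls such as the dioxolanone alone.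

Step 5
Reactants: 9 (5S)-5-[(3E)-4,8-dimethyl-2-oxonona-3,7-dien-1-yl]-2,2,5-trimethyl-1,3-dioxolan-4-one
Product: 11 (3S,5R)-5-[(1E)-2,6-dimethylhepta-1,5-dien-1-yl]-3-hydroxy-3-methyloxolan-2-one, via hydroxy dioxolanone 10 (not isolated)
Conditions: (3aS)-1-methyl-3,3-diphenyltetrahydro-1H,3H-pyrrolo[1,2-c][1,3,2]oxazaborole [(S)-Me-CBS, 0.2 equiv], catecholborane (1.5 equiv), toluene, −78 °C; then MeOH, K2CO3, 0 °C to rt; AcOH
Reagents that add atoms: none
Why: Corey–Bakshi–Shibata reduction with the S catalyst should treat the s-cis alkenyl group as the large substituent and so deliver the 5R allylic alcohol by reagent control, after which carbonate-mediated methanolysis lets the C5 hydroxyl take over the acetonide-bound carboxyl (translactonisation) to give a γ-lactone whose C5 epimer, if formed, is a separable diastereomer.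

Step 6
Reactants: 11 (3S,5R)-5-[(1E)-2,6-dimethylhepta-1,5-dien-1-yl]-3-hydroxy-3-methyloxolan-2-one
Product: 12 (3S,5R)-5-[(1E)-2,6-dimethylhepta-1,5-dien-1-yl]-3-methyloxolane-2,3-diol (mixture at C2)
Conditions: iBu2AlH (2.3 equiv), CH2Cl2, −78 °C; aq. KNaC4H4O6
Reagents that add atoms: none
Why: At −78 °C the aluminium hemiacetal formed from the lactone does not collapse, so the reduction should stop at the lactol (partial lactone reduction), the first equivalent of hydride being consumed by the tertiary hydroxyl.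

Step 7
Reactants: 12 (3S,5R)-5-[(1E)-2,6-dimethylhepta-1,5-dien-1-yl]-3-methyloxolane-2,3-diol
Product: 14 (3S,5R,6E)-3,7,11-trimethyldodeca-1,6,10-triene-3,5-diol, via open-chain hydroxy aldehyde 13 (not isolated)
Conditions: Ph3PCH3Br (4 equiv), KOtBu (3.8 equiv), THF, 0 °C to 40 °C
Reagents that add atoms: methyltriphenylphosphonium bromide, C[P+](c1ccccc1)(c1ccccc1)c1ccccc1.[Br-]
Why: Wittig methylenation of the ring-opened lactol turns the former carboxyl carbon C2 into the C1=C2 vinyl group and releases the C5 hydroxyl, excess ylide covering the two hydroxyl protons, and no stereocentre is involved.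

Step 8
Reactants: 15 3-methoxycyclohex-2-en-1-one
Product: 16 rac-6-hydroxy-3-methoxycyclohex-2-en-1-one
Conditions: KN(SiMe3)2 (1.1 equiv), THF, −78 °C; 2-(phenylsulfonyl)-3-phenyloxaziridine (1.2 equiv), −78 °C; aq. NH4Cl
Reagents that add atoms: 2-(phenylsulfonyl)-3-phenyloxaziridine, O=S(=O)(c1ccccc1)N1OC1c1ccccc1
Why: Kinetic deprotonation of the vinylogous ester takes place at C6, and the cross-conjugated enolate accepts electrophilic oxygen from the N-sulfonyloxaziridine (Davis enolate hydroxylation) to give the racemic acyloin.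

Step 9
Reactants: 16 rac-6-hydroxy-3-methoxycyclohex-2-en-1-one
Product: 17 (6S)-6-hydroxy-3-methoxycyclohex-2-en-1-one
Conditions: Burkholderia cepacia lipase (immobilised), vinyl acetate (3 equiv), tBuOMe, 30 °C, stopped just beyond half conversion; chromatography
Reagents that add atoms: none
Why: Lipase-catalysed irreversible transesterification (kinetic resolution) should acetylate the R alcohol much faster, so that the S alcohol remains and is separated from the R acetate by chromatography.

Step 10
Reactants: 17 (6S)-6-hydroxy-3-methoxycyclohex-2-en-1-one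
Product: 18 (6S)-6-[(tert-butyldimethylsilyl)oxy]-3-methoxycyclohex-2-en-1-one
Conditions: TBSCl, imidazole, DMF, 0 °C to rt
Reagents that add atoms: tert-butyldimethylsilyl chloride, CC(C)(C)[Si](C)(C)Cl
Why: Imidazole-promoted silylation of the secondary hydroxyl runs under nearly neutral conditions that should not enolise the adjacent ketone, so C6 keeps its configuration.

Step 11
Reactants: 18 (6S)-6-[(tert-butyldimethylsilyl)oxy]-3-methoxycyclohex-2-en-1-one
Product: 19 (6S)-2-bromo-6-[(tert-butyldimethylsilyl)oxy]-3-methoxycyclohex-2-en-1-one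
Conditions: N-bromosuccinimide (1.05 equiv), CH2Cl2, 0 °C to rt, dark
Reagents that add atoms: N-bromosuccinimide, O=C1CCC(=O)N1Br
Why: The push–pull enol ether is most nucleophilic at C2, so electrophilic bromination of the vinylogous ester should occur there by addition–elimination and leave C6 alone.

Step 12
Reactants: 14 (3S,5R,6E)-3,7,11-trimethyldodeca-1,6,10-triene-3,5-diol; 19 (6S)-2-bromo-6-[(tert-butyldimethylsilyl)oxy]-3-methoxycyclohex-2-en-1-one (1.3 equiv)
Product: 20 (6S)-6-[(tert-butyldimethylsilyl)oxy]-2-{[(2S,3S,5R)-5-[(1E)-2,6-dimethylhepta-1,5-dien-1-yl]-3-hydroxy-3-methyloxolan-2-yl]methyl}-3-methoxycyclohex-2-en-1-one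
Conditions: Pd(OAc)2 (4 mol %), bis[2-(diphenylphosphino)phenyl] ether (DPE-Phos, 8 mol %), Cs2CO3 (2 equiv), 1,4-dioxane, 90 °C
Reagents that add atoms: none
Why: Oxidative addition of the C2'–Br bond to zerovalent palladium (formed in the flask from Pd(OAc)2 and the phosphine), carbonate-assisted exchange of bromide for the C5 alkoxide, syn-insertion of the C1=C2 vinyl group into the Pd–O bond and C(sp3)–C(sp2) reductive elimination should form O1–C2 and C1–C2' in one catalytic cycle; the closest known reaction is the palladium-catalysed carboetherification of γ-hydroxy alkenes with aryl and alkenyl bromides (Wolfe). The oxolane closes in the 5-exo-trig mode. The new stereocentre C2 is under substrate control: in the cyclic alkoxypalladation transition state the C5 dienyl group and the C3 methyl, which are cis to each other, both lie pseudoequatorial, so C1 emerges trans to both (2S, 2,5-trans). The step must choose among two hydroxyls and three alkenes, and the substrate secures this because only the C5 hydroxyl and the monosubstituted vinyl group can meet in a five-membered ring with a reactive alkene, whereas the C3 hydroxyl could only insert the trisubstituted C6=C7 bond as a tertiary alkoxide. The C3 hydroxyl is left free on purpose, since a silyl group there could migrate to the C5 oxygen, and the chelating bis-phosphine is meant to disfavour β-hydride loss from the allylic alkoxide and Heck coupling. Cs2CO3, the base of the weak-base carboaminations and of palladium-catalysed etherifications of secondary alcohols, replaces the usual alkoxide so that neither the C4' stereocentre next to the ketone nor the vinylogous ester meets a free strong base.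

Step 13
Reactants: 20 (6S)-6-[(tert-butyldimethylsilyl)oxy]-2-{[(2S,3S,5R)-5-[(1E)-2,6-dimethylhepta-1,5-dien-1-yl]-3-hydroxy-3-methyloxolan-2-yl]methyl}-3-methoxycyclohex-2-en-1-one
Product: 21 (4S)-4-[(tert-butyldimethylsilyl)oxy]-2-{[(2S,3S,5R)-5-[(1E)-2,6-dimethylhepta-1,5-dien-1-yl]-3-hydroxy-3-methyloxolan-2-yl]methyl}-3-hydroxycyclohex-2-en-1-one
Conditions: HCl (1 M aq.), THF, 0 °C to rt
Reagents that add atoms: water, O
Why: Dilute aqueous acid protonates the vinylogous ester, water adds at the methoxy-bearing carbon and methanol leaves (vinylogous ester hydrolysis), which should give the enolised 1,3-dione under conditions mild enough for the allylic oxolane and the silyl ether.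

Step 14
Reactants: 21 (4S)-4-[(tert-butyldimethylsilyl)oxy]-2-{[(2S,3S,5R)-5-[(1E)-2,6-dimethylhepta-1,5-dien-1-yl]-3-hydroxy-3-methyloxolan-2-yl]methyl}-3-hydroxycyclohex-2-en-1-one
Product: 22 (4S)-2-{[(2S,3S,5R)-5-[(1E)-2,6-dimethylhepta-1,5-dien-1-yl]-3-hydroxy-3-methyloxolan-2-yl]methyl}-3,4-dihydroxycyclohex-2-en-1-one
Conditions: HF·pyridine, pyridine, THF, 0 °C to rt
Reagents that add atoms: none
Why: Buffered fluoride cleaves the Si–O bond (desilylation) without base, so the C4' carbinol next to the enolised dione should keep its configuration.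

Compound list
1 | (S)-citramalic acid [(2S)-2-hydroxy-2-methylbutanedioic acid] | C[C@](O)(CC(=O)O)C(=O)O | starting material
2 | 2-[(4S)-2,2,4-trimethyl-5-oxo-1,3-dioxolan-4-yl]acetic acid | C[C@@]1(CC(=O)O)OC(C)(C)OC1=O | intermediate
3 | 2-[(4S)-2,2,4-trimethyl-5-oxo-1,3-dioxolan-4-yl]acetyl chloride | C[C@@]1(CC(=O)Cl)OC(C)(C)OC1=O | intermediate
4 | 6-methylhept-5-en-2-one | CC(=O)CCC=C(C)C | starting material
5 | diethyl 6-methylhepta-1,5-dien-2-yl phosphate (enol phosphate) | C=C(CCC=C(C)C)OP(=O)(OCC)OCC | intermediate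
6 | 6-methylhept-5-en-1-yne | C#CCCC=C(C)C | intermediate
7 | [(1E)-2,6-dimethylhepta-1,5-dien-1-yl]dimethylalane | CC(C)=CCC/C(C)=C/[Al](C)C | intermediate
8 | [(1E)-2,6-dimethylhepta-1,5-dien-1-yl]zinc chloride | CC(C)=CCC/C(C)=C/[Zn]Cl | intermediate
9 | (5S)-5-[(3E)-4,8-dimethyl-2-oxonona-3,7-dien-1-yl]-2,2,5-trimethyl-1,3-dioxolan-4-one | CC(C)=CCC/C(C)=C/C(=O)C[C@]1(C)OC(C)(C)OC1=O | intermediate
10 | (5S)-5-[(2R,3E)-2-hydroxy-4,8-dimethylnona-3,7-dien-1-yl]-2,2,5-trimethyl-1,3-dioxolan-4-one | CC(C)=CCC/C(C)=C/[C@H](O)C[C@]1(C)OC(C)(C)OC1=O | intermediate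
11 | (3S,5R)-5-[(1E)-2,6-dimethylhepta-1,5-dien-1-yl]-3-hydroxy-3-methyloxolan-2-one | CC(C)=CCC/C(C)=C/[C@H]1C[C@](C)(O)C(=O)O1 | intermediate
12 | (3S,5R)-5-[(1E)-2,6-dimethylhepta-1,5-dien-1-yl]-3-methyloxolane-2,3-diol (mixture at C2) | CC(C)=CCC/C(C)=C/[C@H]1C[C@](C)(O)C(O)O1 | intermediate
13 | (2S,4R,5E)-2,4-dihydroxy-2,6,10-trimethylundeca-5,9-dienal | CC(C)=CCC/C(C)=C/[C@H](O)C[C@](C)(O)C=O | intermediate
14 | (3S,5R,6E)-3,7,11-trimethyldodeca-1,6,10-triene-3,5-diol | CC(C)=CCC/C(C)=C/[C@H](O)C[C@](C)(O)C=C | intermediate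
15 | 3-methoxycyclohex-2-en-1-one | COC1=CC(=O)CCC1 | starting material
16 | rac-6-hydroxy-3-methoxycyclohex-2-en-1-one | COC1=CC(=O)C(O)CC1 | intermediate
17 | (6S)-6-hydroxy-3-methoxycyclohex-2-en-1-one | COC1=CC(=O)[C@@H](O)CC1 | intermediate
18 | (6S)-6-[(tert-butyldimethylsilyl)oxy]-3-methoxycyclohex-2-en-1-one | COC1=CC(=O)[C@@H](O[Si](C)(C)C(C)(C)C)CC1 | intermediate
19 | (6S)-2-bromo-6-[(tert-butyldimethylsilyl)oxy]-3-methoxycyclohex-2-en-1-one | COC1=C(Br)C(=O)[C@@H](O[Si](C)(C)C(C)(C)C)CC1 | intermediate
20 | (6S)-6-[(tert-butyldimethylsilyl)oxy]-2-{[(2S,3S,5R)-5-[(1E)-2,6-dimethylhepta-1,5-dien-1-yl]-3-hydroxy-3-methyloxolan-2-yl]methyl}-3-methoxycyclohex-2-en-1-one | CC(C)=CCC/C(C)=C/[C@H]1C[C@](C)(O)[C@H](CC2=C(OC)CC[C@H](O[Si](C)(C)C(C)(C)C)C2=O)O1 | intermediate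
21 | (4S)-4-[(tert-butyldimethylsilyl)oxy]-2-{[(2S,3S,5R)-5-[(1E)-2,6-dimethylhepta-1,5-dien-1-yl]-3-hydroxy-3-methyloxolan-2-yl]methyl}-3-hydroxycyclohex-2-en-1-one | CC(C)=CCC/C(C)=C/[C@H]1C[C@](C)(O)[C@H](CC2=C(O)[C@@H](O[Si](C)(C)C(C)(C)C)CCC2=O)O1 | intermediate
22 | (4S)-2-{[(2S,3S,5R)-5-[(1E)-2,6-dimethylhepta-1,5-dien-1-yl]-3-hydroxy-3-methyloxolan-2-yl]methyl}-3,4-dihydroxycyclohex-2-en-1-one | CC(C)=CCC/C(C)=C/[C@H]1C[C@](C)(O)[C@H](CC2=C(O)[C@@H](O)CCC2=O)O1 | target

Total step count: 14. Longest linear sequence: 9 steps (1, 2, 4, 5, 6, 7, 12, 13, 14).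

Steps most likely to fail

Step 12. Formation of the palladium alkoxide under carbonate may be too slow, so that Heck-type insertion at the vinyl group or β-hydride loss from the allylic C5 alkoxide takes over. Reductive elimination from the hindered alkenyl group may stall, or base may erode the configuration at C4'. The fallback gives up the one-step union, sets out from 14 and 18 and returns at 21. Cobalt-catalysed aerobic oxidative cyclisation of 14 (Co(modp)2, the bis(1-morpholinocarbamoyl-4,4-dimethylpentane-1,3-dionato) complex of divalent cobalt, O2, tBuOOH, iPrOH, 55 °C), a reaction selective for 2,5-trans oxolanes from γ-hydroxy terminal alkenes, would give [(2S,3S,5R)-5-[(1E)-2,6-dimethylhepta-1,5-dien-1-yl]-3-hydroxy-3-methyloxolan-2-yl]methanol F1. Selective oxidation of its primary hydroxyl (TEMPO, PhI(OAc)2, CH2Cl2) would give (2R,3S,5R)-5-[(1E)-2,6-dimethylhepta-1,5-dien-1-yl]-3-hydroxy-3-methyloxolane-2-carbaldehyde F2. Hydrolysis of 18 (1 M HCl, THF) would give (4S)-4-[(tert-butyldimethylsilyl)oxy]cyclohexane-1,3-dione F3, and organocatalytic reductive alkylation of this dione with the aldehyde (L-proline cat., Hantzsch ester, CH2Cl2, rt; Knoevenagel condensation followed by hydride transfer) would give 21.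

Step 9. The lipase may discriminate poorly between the enantiomers or acylate the S alcohol preferentially, which would leave material of low or opposite enantiomeric purity. The fallback sets out from 16 and returns at 17. Esterification with (S)-2-methoxy-2-phenylacetic acid (DCC, DMAP cat., CH2Cl2) and separation of the two diastereomeric esters by chromatography or crystallisation would give (1S)-4-methoxy-2-oxocyclohex-3-en-1-yl (2S)-2-methoxy-2-phenylacetate F4, and mild methanolysis (K2CO3 cat., MeOH, 0 °C) would release 17.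

Step 4. A methyl group may be transferred from residual aluminium or zinc species to the acylpalladium intermediate, or Lewis-acidic organoaluminium may attack the dioxolanone and cause β-elimination in the β-alkoxy ketone. The fallback sets out from 6 and 3 and returns at 9. Carboalumination of 6 as before, followed by I2 (THF, −30 °C), would give (1E)-1-iodo-2,6-dimethylhepta-1,5-diene F5. Rosenmund reduction of 3 (H2, Pd/BaSO4, 2,6-lutidine, THF) would give 2-[(4S)-2,2,4-trimethyl-5-oxo-1,3-dioxolan-4-yl]acetaldehyde F6. Nozaki–Hiyama–Kishi coupling of the two (CrCl2, NiCl2 cat., DMSO, rt) would give (5S)-5-[(3E)-2-hydroxy-4,8-dimethylnona-3,7-dien-1-yl]-2,2,5-trimethyl-1,3-dioxolan-4-one F7 as a mixture of carbinol epimers, and Dess–Martin periodinane oxidation would return 9.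

Further compounds
F1 | step 12 | [(2S,3S,5R)-5-[(1E)-2,6-dimethylhepta-1,5-dien-1-yl]-3-hydroxy-3-methyloxolan-2-yl]methanol | CC(C)=CCC/C(C)=C/[C@H]1C[C@](C)(O)[C@H](CO)O1
F2 | step 12 | (2R,3S,5R)-5-[(1E)-2,6-dimethylhepta-1,5-dien-1-yl]-3-hydroxy-3-methyloxolane-2-carbaldehyde | CC(C)=CCC/C(C)=C/[C@H]1C[C@](C)(O)[C@H](C=O)O1
F3 | step 12 | (4S)-4-[(tert-butyldimethylsilyl)oxy]cyclohexane-1,3-dione | O=C1CC[C@H](O[Si](C)(C)C(C)(C)C)C(=O)C1
F4 | step 9 | (1S)-4-methoxy-2-oxocyclohex-3-en-1-yl (2S)-2-methoxy-2-phenylacetate | COC1=CC(=O)[C@@H](OC(=O)[C@@H](OC)c2ccccc2)CC1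
F5 | step 4 | (1E)-1-iodo-2,6-dimethylhepta-1,5-diene | CC(C)=CCC/C(C)=C/I
F6 | step 4 | 2-[(4S)-2,2,4-trimethyl-5-oxo-1,3-dioxolan-4-yl]acetaldehyde | C[C@@]1(CC=O)OC(C)(C)OC1=O
F7 | step 4 | (5S)-5-[(3E)-2-hydroxy-4,8-dimethylnona-3,7-dien-1-yl]-2,2,5-trimethyl-1,3-dioxolan-4-one (both carbinol epimers) | CC(C)=CCC/C(C)=C/C(O)C[C@]1(C)OC(C)(C)OC1=O
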